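**Strategy.** Ring B is disconnected across its C2–C3 and C1–C6 bonds. A thermal Danheiser benzannulation joins 2,4,6-trimethoxyphenyl ethynyl ether, which already carries ring A on oxygen, to the vinylketene from 3-isopropoxy-4-methoxycyclobut-2-en-1-one; one operation builds ring B, the hindered A–O–B ether and a free phenol. The step exploits the ring B pattern: ether oxygen at C1 meta to oxygen at C3, hydrogens at C2 and C6, adjacent oxygens at C4 and C5. Since C3 and C5 are equivalent sites (both meta to C1, both next to C4), the new phenol is already the oxygen that must bear ring C; it is coupled directly with a C–D–E aryl bromide before global dealkylation.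

Key step: step 6

Remark: the target has no stereocentre; 9, 11, 12, 14, 16 and 23 are racemic and their stereocentres vanish later; ring B is numbered C1 (oxygen to ring A), C2–H, C3 (oxygen to ring C), C4 and C5 (hydroxyls), C6–H.

**Route**

Step 1
Reactants: 1 2,4,6-trimethoxyphenol; 2 trichloroethylene
Product: 4 (E)-2-[(1,2-dichloroethenyl)oxy]-1,3,5-trimethoxybenzene, via dichloroacetylene 3 (not isolated)
Conditions: K2CO3, DMF, 70 °C
Reagents that add atoms: none
Why: Base removes HCl from trichloroethylene to give dichloroacetylene in solution, and anti addition of the phenoxide should give the (E)-dichlorovinyl ether (dichlorovinylation of a phenol).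

Step 2
Reactants: 4 (E)-2-[(1,2-dichloroethenyl)oxy]-1,3,5-trimethoxybenzene
Product: 7 2-(ethynyloxy)-1,3,5-trimethoxybenzene, via chloroalkyne 5 (not isolated), via lithium acetylide 6 (not isolated)
Conditions: n-BuLi (2.2 equiv), THF, −78 to −40 °C; then H2O, −78 °C
Reagents that add atoms: none
Why: Dehydrochlorination followed by chlorine–lithium exchange and protonation is the standard dichlorovinyl ether route to ynol ethers, and at −78 °C lithiation of ring A between its methoxy groups should not compete.

Step 3
Reactants: 8 diisopropyl squarate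
Product: 10 3-isopropoxycyclobut-3-ene-1,2-dione, via hydroxycyclobutenone 9 (not isolated)
Conditions: LiAlH(OtBu)3, THF, −78 °C; aq. work-up; then conc. HCl (cat.), CH2Cl2, rt
Reagents that add atoms: none
Why: A single 1,2-hydride addition to one squarate carbonyl, then acid-induced loss of isopropanol with carbonyl transposition, is the established squarate-to-cyclobutenedione sequence.

Step 4
Reactants: 10 3-isopropoxycyclobut-3-ene-1,2-dione
Product: 11 4-hydroxy-3-isopropoxycyclobut-2-en-1-one (racemic)
Conditions: LiAlH(OtBu)3 (1.0 equiv), THF, −78 °C; aq. potassium sodium tartrate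
Reagents that add atoms: none
Why: The ketone next to the alkoxy-bearing carbon is more electrophilic than the vinylogous ester carbonyl, so one hydride equivalent at low temperature should reduce it selectively (chemoselective 1,2-reduction, as in nucleophile additions to 3-alkoxycyclobutenediones); the new stereocentre is racemic and is lost in step 6.

Step 5
Reactants: 11 4-hydroxy-3-isopropoxycyclobut-2-en-1-one
Product: 12 3-isopropoxy-4-methoxycyclobut-2-en-1-one (racemic)
Conditions: MeI, Ag2O, MeCN, rt, dark
Reagents that add atoms: iodomethane, CI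
Why: Purdie methylation etherifies the hydroxyl under neutral conditions that the acid- and base-sensitive cyclobutenone should tolerate, and a methyl ether (unlike a silyl ether) cannot migrate to the neighbouring phenol oxygen formed in step 6.

Step 6
Reactants: 7 2-(ethynyloxy)-1,3,5-trimethoxybenzene; 12 3-isopropoxy-4-methoxycyclobut-2-en-1-one
Product: 17 3-isopropoxy-2-methoxy-5-(2,4,6-trimethoxyphenoxy)phenol, via vinylketene 13 (not isolated), via vinylcyclobutenone 14 (not isolated), via dienylketene 15 (not isolated), via cyclohexadienone 16 (not isolated)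
Conditions: 7 (2 equiv), PhMe, 110 °C, sealed tube, Ar; then K2CO3, MeOH, rt
Reagents that add atoms: none
Why: Heating opens 12 by conrotatory 4π cleavage (methoxy group turning outward) to vinylketene 13; the nucleophilic terminal carbon of ynol ether 7 attacks the ketene carbonyl carbon and the oxygen-bearing alkyne carbon bonds to the ketene α-carbon, giving [2+2] adduct 14 and with it the C2–C3 and C1–C6 bonds of ring B. A second 4π opening gives dienylketene 15, which closes ring B by thermal 6π electrocyclization between the ketene carbon (C3) and the methoxy-bearing terminus (C4), and dienone 16 enolizes to phenol 17. The closest known reaction type is the Danheiser benzannulation of cyclobutenones with alkoxy- and siloxyalkynes; an aryloxyalkyne and a 3,4-dioxygenated cyclobutenone are new substrates within that class. No stereocentre is formed, and the racemic centre of 12 disappears on aromatization. The step needs regiocontrol in the [2+2] event, which the polarization of the ynol ether secures (ring A oxygen meta to the new hydroxyl), and it needs capture of 13 to outrun ketene dimerization, which excess 7 (no β-hydrogen, hence no retro-ene loss on heating) should provide. The carbonate–methanol treatment returns any phenol that was acylated by unreacted ketene.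

Step 7
Reactants: 18 2,6-dimethoxyphenol; 19 5-bromo-1,2,3-trimethoxybenzene
Product: 20 1,3-dimethoxy-2-(3,4,5-trimethoxyphenoxy)benzene
Conditions: CuI (cat.), picolinic acid, K3PO4, DMSO, 100 °C, Ar
Reagents that add atoms: none
Why: Ullmann-type copper-catalysed diaryl ether synthesis with a ligand system that accepts 2,6-disubstituted phenols, here joined to an unhindered aryl bromide under exclusion of air.

Step 8
Reactants: 20 1,3-dimethoxy-2-(3,4,5-trimethoxyphenoxy)benzene
Product: 22 [3,5-dimethoxy-4-(3,4,5-trimethoxyphenoxy)phenyl]boronic acid, via pinacol boronate 21 (not isolated)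
Conditions: [Ir(OMe)(cod)]2 (cat.), 4,4′-di-tert-butyl-2,2′-bipyridine, B2pin2 (0.6 equiv), THF, 80 °C; then NaIO4, THF–H2O, 1 M HCl, rt
Reagents that add atoms: bis(pinacolato)diboron, CC1(C)OB(OC1(C)C)B1OC(C)(C)C(C)(C)O1; water, O
Why: Iridium-catalysed C–H borylation is sterically controlled and the only C–H without an ortho substituent is the one para to the aryloxy group on ring D (the ring E hydrogens are flanked on both sides), and periodate cleavage of the pinacol ester in the same pot gives the boronic acid.

Step 9
Reactants: 19 5-bromo-1,2,3-trimethoxybenzene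
Product: 24 6-bromo-2,3,4-trimethoxybenzaldehyde, via chloro ether 23 (not isolated)
Conditions: Cl2CHOMe, TiCl4, CH2Cl2, 0 °C; then H2O
Reagents that add atoms: dichloromethyl methyl ether, COC(Cl)Cl; water, O
Why: Rieche formylation; the two free positions of 19 are equivalent (each ortho and para to methoxy groups), so only one aldehyde can form, with the formyl group between bromine and a methoxy group.

Step 10
Reactants: 24 6-bromo-2,3,4-trimethoxybenzaldehyde
Product: 26 6-bromo-2,3,4-trimethoxyphenol, via aryl formate 25 (not isolated)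
Conditions: mCPBA, CH2Cl2, rt; then K2CO3 (cat.), MeOH
Reagents that add atoms: mCPBA, OOC(=O)c1cccc(Cl)c1
Why: Dakin-type Baeyer–Villiger oxidation, in which the electron-rich aryl group migrates and the formate is methanolysed, places the hydroxyl between bromine and methoxy without any regiochemical question.

Step 11
Reactants: 26 6-bromo-2,3,4-trimethoxyphenol; 22 [3,5-dimethoxy-4-(3,4,5-trimethoxyphenoxy)phenyl]boronic acid
Product: 27 1-bromo-2-[3,5-dimethoxy-4-(3,4,5-trimethoxyphenoxy)phenoxy]-3,4,5-trimethoxybenzene
Conditions: Cu(OAc)2 (1 equiv), pyridine, 4 Å MS, CH2Cl2, dry air, rt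
Reagents that add atoms: none
Why: Chan–Lam oxidative O-arylation runs at room temperature, accepts ortho-halogenated 2,6-disubstituted phenols and leaves the aryl bromide intact, so the C–O–D ether should form with the ring C bromine kept for step 12.

Step 12
Reactants: 17 3-isopropoxy-2-methoxy-5-(2,4,6-trimethoxyphenoxy)phenol; 27 1-bromo-2-[3,5-dimethoxy-4-(3,4,5-trimethoxyphenoxy)phenoxy]-3,4,5-trimethoxybenzene
Product: 28 fully protected pentamer (target with twelve methyl ethers and an isopropyl ether on ring B C5)
Conditions: CuI (cat.), picolinic acid, K3PO4, DMSO, 100 °C, Ar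
Reagents that add atoms: none
Why: Ullmann-type copper-catalysed diaryl ether synthesis; 17 has a single hydroxyl and 27 a single halogen, so only the B–O–C bond can form, and the picolinic acid system is suited to ortho-substituted, electron-rich partners.

Step 13
Reactants: 28 fully protected pentamer
Product: 29 target CNP0228612.0
Conditions: BBr3 (excess), CH2Cl2, −78 °C to rt; then H2O, 0 °C, Ar
Reagents that add atoms: none
Why: Lewis acid dealkylation should cleave the twelve methyl ethers and the isopropyl ether by bromide attack at the boron-activated alkyl carbons, while the four diaryl ether links offer no sp3 carbon and persist; handling under argon protects the pyrogallol-type rings.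

**Compound list**

1 | 2,4,6-trimethoxyphenol | COc1cc(OC)c(O)c(OC)c1 | starting material
2 | trichloroethylene | ClC=C(Cl)Cl | starting material
3 | dichloroacetylene (not isolated) | ClC#CCl | intermediate
4 | (E)-2-[(1,2-dichloroethenyl)oxy]-1,3,5-trimethoxybenzene | Cl/C=C(/Cl)Oc1c(OC)cc(OC)cc1OC | intermediate
5 | 2-[(chloroethynyl)oxy]-1,3,5-trimethoxybenzene (not isolated) | ClC#COc1c(OC)cc(OC)cc1OC | intermediate
6 | lithium (2,4,6-trimethoxyphenoxy)acetylide (not isolated) | [Li]C#COc1c(OC)cc(OC)cc1OC | intermediate
7 | 2-(ethynyloxy)-1,3,5-trimethoxybenzene (2,4,6-trimethoxyphenyl ethynyl ether) | C#COc1c(OC)cc(OC)cc1OC | intermediate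
8 | diisopropyl squarate | CC(C)OC1=C(OC(C)C)C(=O)C1=O | starting material
9 | 4-hydroxy-2,3-diisopropoxycyclobut-2-en-1-one (racemic, not isolated) | CC(C)OC1=C(OC(C)C)C(=O)C1O | intermediate
10 | 3-isopropoxycyclobut-3-ene-1,2-dione | CC(C)OC1=CC(=O)C1=O | intermediate
11 | 4-hydroxy-3-isopropoxycyclobut-2-en-1-one (racemic) | CC(C)OC1=CC(=O)C1O | intermediate
12 | 3-isopropoxy-4-methoxycyclobut-2-en-1-one (racemic) | CC(C)OC1=CC(=O)C1OC | intermediate
13 | (Z)-3-isopropoxy-4-methoxybuta-1,3-dien-1-one (not isolated) | O=C=C/C(OC(C)C)=C/OC | intermediate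
14 | 4-[(Z)-1-isopropoxy-2-methoxyethenyl]-3-(2,4,6-trimethoxyphenoxy)cyclobut-2-en-1-one (racemic, not isolated) | O=C1C=C(Oc2c(OC)cc(OC)cc2OC)C1/C(OC(C)C)=C/OC | intermediate
15 | (3E,5Z)-5-isopropoxy-6-methoxy-3-(2,4,6-trimethoxyphenoxy)hexa-1,3,5-trien-1-one (not isolated) | O=C=C/C(Oc1c(OC)cc(OC)cc1OC)=C\C(OC(C)C)=C\OC | intermediate
16 | 5-isopropoxy-6-methoxy-3-(2,4,6-trimethoxyphenoxy)cyclohexa-2,4-dien-1-one (racemic, not isolated) | O=C1C=C(Oc2c(OC)cc(OC)cc2OC)C=C(OC(C)C)C1OC | intermediate
17 | 3-isopropoxy-2-methoxy-5-(2,4,6-trimethoxyphenoxy)phenol | Oc1cc(Oc2c(OC)cc(OC)cc2OC)cc(OC(C)C)c1OC | intermediate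
18 | 2,6-dimethoxyphenol | COc1cccc(OC)c1O | starting material
19 | 5-bromo-1,2,3-trimethoxybenzene | COc1cc(Br)cc(OC)c1OC | starting material
20 | 1,3-dimethoxy-2-(3,4,5-trimethoxyphenoxy)benzene | COc1cccc(OC)c1Oc1cc(OC)c(OC)c(OC)c1 | intermediate
21 | 2-[3,5-dimethoxy-4-(3,4,5-trimethoxyphenoxy)phenyl]-4,4,5,5-tetramethyl-1,3,2-dioxaborolane (not isolated) | COc1cc(B2OC(C)(C)C(C)(C)O2)cc(OC)c1Oc1cc(OC)c(OC)c(OC)c1 | intermediate
22 | [3,5-dimethoxy-4-(3,4,5-trimethoxyphenoxy)phenyl]boronic acid | COc1cc(B(O)O)cc(OC)c1Oc1cc(OC)c(OC)c(OC)c1 | intermediate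
23 | 1-bromo-2-[chloro(methoxy)methyl]-3,4,5-trimethoxybenzene (racemic, not isolated) | COC(Cl)c1c(Br)cc(OC)c(OC)c1OC | intermediate
24 | 6-bromo-2,3,4-trimethoxybenzaldehyde | COc1cc(Br)c(C=O)c(OC)c1OC | intermediate
25 | 6-bromo-2,3,4-trimethoxyphenyl formate (not isolated) | COc1cc(Br)c(OC=O)c(OC)c1OC | intermediate
26 | 6-bromo-2,3,4-trimethoxyphenol | COc1cc(Br)c(O)c(OC)c1OC | intermediate
27 | 1-bromo-2-[3,5-dimethoxy-4-(3,4,5-trimethoxyphenoxy)phenoxy]-3,4,5-trimethoxybenzene | COc1cc(Br)c(Oc2cc(OC)c(Oc3cc(OC)c(OC)c(OC)c3)c(OC)c2)c(OC)c1OC | intermediate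
28 | fully protected pentamer (ring A 2,4,6-trimethoxy; ring B C4 methoxy, C5 isopropoxy; ring C trimethoxy; ring D dimethoxy; ring E trimethoxy) | COc1cc(OC)c(Oc2cc(OC(C)C)c(OC)c(Oc3cc(OC)c(OC)c(OC)c3Oc3cc(OC)c(Oc4cc(OC)c(OC)c(OC)c4)c(OC)c3)c2)c(OC)c1 | intermediate
29 | CNP0228612.0 | Oc1cc(O)c(Oc2cc(O)c(O)c(Oc3cc(O)c(O)c(O)c3Oc3cc(O)c(Oc4cc(O)c(O)c(O)c4)c(O)c3)c2)c(O)c1 | target

**Step count**

Total steps: 13. Longest linear sequence: 6 steps (3, 4, 5, 6, 12, 13).

**Steps most likely to fail**

1. Step 6. The vinylketene may be consumed by dimerization or by acylating the phenol as it forms, or the terminal ynol ether may oligomerize before the [2+2] capture; the second electrocyclic opening may also stall. The fallback sets out from 1 and makes the A–O–B ether by Ullmann-type coupling instead. Compound 1 and commercial 5-bromo-2,3-dimethoxybenzaldehyde (CuI, picolinic acid, K3PO4, DMSO, 100 °C) should give 2,3-dimethoxy-5-(2,4,6-trimethoxyphenoxy)benzaldehyde F1. Dakin oxidation (mCPBA, CH2Cl2; then K2CO3, MeOH) passes through 2,3-dimethoxy-5-(2,4,6-trimethoxyphenoxy)phenyl formate F2 to 2,3-dimethoxy-5-(2,4,6-trimethoxyphenoxy)phenol F3, the analogue of 17 with methyl in place of isopropyl. F3 and 27 under the conditions of step 12 should give the tridecamethyl ether of the target F4, and the conditions of step 13 bring the route back at 29.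

2. Step 12. Oxidative addition at the electron-rich bromide flanked by an aryloxy group may be slow, so that protodebromination or degradation of the phenoxide at 100 °C takes over. The fallback sets out from 17 and builds ring C onto it stepwise. Coupling of 17 with aldehyde 24, whose bromine is activated by the ortho formyl group (CuI, picolinic acid, K3PO4, DMSO, 90 °C), should give 6-[3-isopropoxy-2-methoxy-5-(2,4,6-trimethoxyphenoxy)phenoxy]-2,3,4-trimethoxybenzaldehyde F5. Dakin oxidation (mCPBA; then K2CO3, MeOH) through 6-[3-isopropoxy-2-methoxy-5-(2,4,6-trimethoxyphenoxy)phenoxy]-2,3,4-trimethoxyphenyl formate F6 gives 6-[3-isopropoxy-2-methoxy-5-(2,4,6-trimethoxyphenoxy)phenoxy]-2,3,4-trimethoxyphenol F7. Chan–Lam coupling of F7 with 22 under the conditions of step 11 brings the route back at 28.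

3. Step 11. Divalent copper and air may oxidize the electron-rich phenol, or protodeboronation of 22 may outpace transmetalation to the hindered copper phenoxide. The fallback sets out from 22 and replaces the oxidative coupling by a halide-selective one without oxidant. Ipso-iodination of 22 (I2, K2CO3, MeCN, 80 °C) should give 5-iodo-1,3-dimethoxy-2-(3,4,5-trimethoxyphenoxy)benzene F8. Ullmann-type coupling of 26 with F8 under argon (CuI, picolinic acid, K3PO4, DMSO, 80 °C), where the aryl iodide should react well before the ring C bromide, brings the route back at 27.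

**Further compounds**

F1 | step 6 | 2,3-dimethoxy-5-(2,4,6-trimethoxyphenoxy)benzaldehyde | O=Cc1cc(Oc2c(OC)cc(OC)cc2OC)cc(OC)c1OC
F2 | step 6 | 2,3-dimethoxy-5-(2,4,6-trimethoxyphenoxy)phenyl formate | O=COc1cc(Oc2c(OC)cc(OC)cc2OC)cc(OC)c1OC
F3 | step 6 | 2,3-dimethoxy-5-(2,4,6-trimethoxyphenoxy)phenol | Oc1cc(Oc2c(OC)cc(OC)cc2OC)cc(OC)c1OC
F4 | step 6 | tridecamethyl ether of the target | COc1cc(OC)c(Oc2cc(OC)c(OC)c(Oc3cc(OC)c(OC)c(OC)c3Oc3cc(OC)c(Oc4cc(OC)c(OC)c(OC)c4)c(OC)c3)c2)c(OC)c1
F5 | step 12 | 6-[3-isopropoxy-2-methoxy-5-(2,4,6-trimethoxyphenoxy)phenoxy]-2,3,4-trimethoxybenzaldehyde | COc1cc(Oc2cc(Oc3c(OC)cc(OC)cc3OC)cc(OC(C)C)c2OC)c(C=O)c(OC)c1OC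
F6 | step 12 | 6-[3-isopropoxy-2-methoxy-5-(2,4,6-trimethoxyphenoxy)phenoxy]-2,3,4-trimethoxyphenyl formate | COc1cc(Oc2cc(Oc3c(OC)cc(OC)cc3OC)cc(OC(C)C)c2OC)c(OC=O)c(OC)c1OC
F7 | step 12 | 6-[3-isopropoxy-2-methoxy-5-(2,4,6-trimethoxyphenoxy)phenoxy]-2,3,4-trimethoxyphenol | COc1cc(Oc2cc(Oc3c(OC)cc(OC)cc3OC)cc(OC(C)C)c2OC)c(O)c(OC)c1OC
F8 | step 11 | 5-iodo-1,3-dimethoxy-2-(3,4,5-trimethoxyphenoxy)benzene | COc1cc(I)cc(OC)c1Oc1cc(OC)c(OC)c(OC)c1
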